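**Assumption:** lupalbigenin (5,7,4'-trihydroxy-6,3'-diprenylisoflavone) has no stereocentres, and the prenyl alkenes have no E/Z isomers, so there is no enantiomer to control.

## Retrosynthetic overview
1. Lupalbigenin ⇐ global demethylation and MOM removal of the fully protected isoflavone **18**.
2. The C3–C1' bond is made last by Suzuki–Miyaura coupling of 3-iodochromone **9** with aryl-Bpin **17**. These two fragments are of similar size.
3. **9** ⇐ enaminone/I2 closure of the pyranone ring from 2-hydroxyacetophenone **7** ⇐ Fries-type acylation of **6** ⇐ Ir C–H borylation and oxidation of **4** ⇐ DoM prenylation of resorcinol dimethyl ether. Ring A comes from resorcinol, and the third oxygen is added by borylation/oxidation.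
4. **17** ⇐ 4-bromophenol via allylation, Claisen rearrangement, MOM protection, cross-metathesis to the prenyl group, and Miyaura borylation.
5. Both benzene rings pre-exist in the starting materials, the pyranone ring closes at Step 7, and the biaryl bond forms in Step 13.

## Route

**Step 1**
Reactants: **1** resorcinol
Product: **2** 1,3-dimethoxybenzene
Conditions: MeI, K2CO3, acetone, reflux
Reagents that add atoms: iodomethane, CI
Why: Williamson O-methylation protects both phenols and sets up directed lithiation and steric C–H borylation.

**Step 2**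
Reactants: **2**; **3** prenyl bromide (1-bromo-3-methylbut-2-ene)
Product: **4** 2-prenyl-1,3-dimethoxybenzene
Conditions: n-BuLi, THF, 0 °C→rt; then CuI (10 mol%), **3**, –78 °C→rt
Reagents that add atoms: none beyond reactant **3**
Why: Directed ortho-metalation puts lithium exclusively between the two OMe groups, and Cu-catalysed SN2 alkylation delivers the linear prenyl group at the future C6.

**Step 3**
Reactants: **4**
Product: **5** 2-(3,5-dimethoxy-4-prenylphenyl)-4,4,5,5-tetramethyl-1,3,2-dioxaborolane
Conditions: B2pin2 (0.6 equiv), [Ir(OMe)(cod)]2 (1.5 mol%), dtbpy (3 mol%), THF, 80 °C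
Reagents that add atoms: bis(pinacolato)diboron, CC1(C)OB(OC1(C)C)B2OC(C)(C)C(C)(C)O2
Why: Ir-catalysed C–H borylation is sterically controlled and occurs at the only position meta to all substituents (C5), which is the site of the third ring oxygen.

**Step 4**
Reactants: **5**
Product: **6** 3,5-dimethoxy-4-prenylphenol
Conditions: 30% H2O2, NaOH (aq), THF, 0 °C→rt
Reagents that add atoms: hydrogen peroxide, OO
Why: Oxidative C–B to C–O conversion (boronate oxidation) gives the phloroglucinol-pattern phenol, which will become the ring oxygen O1.

**Step 5**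
Reactants: **6**
Product: **7** 1-[6-hydroxy-2,4-dimethoxy-3-(3-methylbut-2-enyl)phenyl]ethan-1-one
Conditions: AcOH, BF3·OEt2, 60 °C
Reagents that add atoms: acetic acid, CC(=O)O
Why: BF3-promoted Friedel–Crafts (Fries-type) C-acylation occurs ortho to the free OH. Both ortho positions are equivalent, and the OH ends up para to the prenyl group, which is the correct geometry for a 6-prenyl chromone.

**Step 6**
Reactants: **7**
Product: **8** (E)-3-(dimethylamino)-1-[6-hydroxy-2,4-dimethoxy-3-prenylphenyl]prop-2-en-1-one
Conditions: DMF-DMA, toluene, 110 °C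
Reagents that add atoms: N,N-dimethylformamide dimethyl acetal, CN(C)C(OC)OC
Why: Bredereck-type condensation of the acetyl CH3 with DMF-DMA gives the enaminone, which supplies C2 of the chromone.

**Step 7**
Reactants: **8**
Product: **9** 3-iodo-5,7-dimethoxy-6-prenylchromone
Conditions: I2, CHCl3, rt
Reagents that add atoms: iodine, II
Why: Electrophilic α-iodination of the enaminone is followed by oxa-6-endo cyclisation of the phenol and loss of Me2NH. This builds the pyranone ring with iodine at C3.

**Step 8**
Reactants: **10** 4-bromophenol; **11** allyl bromide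
Product: **12** 1-(allyloxy)-4-bromobenzene
Conditions: K2CO3, acetone, reflux
Reagents that add atoms: none beyond reactant **11**
Why: Williamson O-allylation.

**Step 9**
Reactants: **12**
Product: **13** 2-allyl-4-bromophenol
Conditions: neat, 200 °C (or PhNEt2, reflux)
Reagents that add atoms: none
Why: Aromatic Claisen [3,3] rearrangement goes to the ortho position because the para position is blocked by Br.

**Step 10**
Reactants: **13**
Product: **14** 2-allyl-4-bromo-1-(methoxymethoxy)benzene
Conditions: MOMCl, i-Pr2NEt, CH2Cl2, 0 °C→rt
Reagents that add atoms: chloromethyl methyl ether, COCCl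
Why: MOM protection of the phenol keeps it inert to the Ru and Pd steps and it is removed under the final deprotection.

**Step 11**
Reactants: **14**; **15** 2-methyl-2-butene
Product: **16** 4-bromo-1-(methoxymethoxy)-2-(3-methylbut-2-enyl)benzene
Conditions: Grubbs II (5 mol%), **15** (10 equiv), CH2Cl2, 40 °C (sealed)
Reagents that add atoms: none beyond reactant **15**
Why: Olefin cross-metathesis converts the terminal allyl alkene into the trisubstituted prenyl alkene, with propene as the by-product.

**Step 12**
Reactants: **16**
Product: **17** 2-[4-(methoxymethoxy)-3-prenylphenyl]-4,4,5,5-tetramethyl-1,3,2-dioxaborolane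
Conditions: B2pin2, PdCl2(dppf), KOAc, dioxane, 80 °C
Reagents that add atoms: bis(pinacolato)diboron, CC1(C)OB(OC1(C)C)B2OC(C)(C)C(C)(C)O2
Why: Miyaura borylation converts the aryl bromide into the boronate; the prenyl alkene and MOM ether are inert.

**Step 13**
Reactants: **9** and **17**
Product: **18** 5,7-dimethoxy-3-[4-(methoxymethoxy)-3-prenylphenyl]-6-prenylchromone
Conditions: Pd(PPh3)4 (5 mol%), Na2CO3 (aq), DME, 80 °C
Reagents that add atoms: none
Why: Suzuki–Miyaura coupling of the vinylic C–I bond with the arylboronate forms the C3–C1' isoflavone bond; no stereocentre is involved.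

**Step 14**
Reactants: **18**
Product: **19** lupalbigenin
Conditions: BBr3 (8 equiv), CH2Cl2, –78 °C→0 °C, 4 h; MeOH quench
Reagents that add atoms: none (the O–H hydrogens come from the quench)
Why: BBr3 cleaves the 5-OMe, 7-OMe and 4'-OMOM groups, giving the three free phenols while the chromone and both prenyl groups are retained at low temperature.

## Compound list
1 | resorcinol | Oc1cccc(O)c1 | starting material
2 | 1,3-dimethoxybenzene | COc1cccc(OC)c1 | intermediate
3 | prenyl bromide | CC(C)=CCBr | starting material
4 | 2-prenyl-1,3-dimethoxybenzene | COc1cccc(OC)c1CC=C(C)C | intermediate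
5 | 3,5-dimethoxy-4-prenylphenyl-Bpin | COc1cc(B2OC(C)(C)C(C)(C)O2)cc(OC)c1CC=C(C)C | intermediate
6 | 3,5-dimethoxy-4-prenylphenol | COc1cc(O)cc(OC)c1CC=C(C)C | intermediate
7 | 2-hydroxy-4,6-dimethoxy-3-prenylacetophenone | CC(=O)c1c(O)cc(OC)c(CC=C(C)C)c1OC | intermediate
8 | enaminone (E) | CN(C)/C=C/C(=O)c1c(O)cc(OC)c(CC=C(C)C)c1OC | intermediate
9 | 3-iodo-5,7-dimethoxy-6-prenylchromone | COc1cc2occ(I)c(=O)c2c(OC)c1CC=C(C)C | intermediate
10 | 4-bromophenol | Oc1ccc(Br)cc1 | starting material
11 | allyl bromide | C=CCBr | starting material
12 | 1-(allyloxy)-4-bromobenzene | C=CCOc1ccc(Br)cc1 | intermediate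
13 | 2-allyl-4-bromophenol | C=CCc1cc(Br)ccc1O | intermediate
14 | 2-allyl-4-bromo-1-(MOMO)benzene | C=CCc1cc(Br)ccc1OCOC | intermediate
15 | 2-methyl-2-butene | CC=C(C)C | starting material
16 | 4-bromo-1-(MOMO)-2-prenylbenzene | CC(C)=CCc1cc(Br)ccc1OCOC | intermediate
17 | 4-MOMO-3-prenylphenyl-Bpin | CC(C)=CCc1cc(B2OC(C)(C)C(C)(C)O2)ccc1OCOC | intermediate
18 | 5,7-dimethoxy-3-(4-MOMO-3-prenylphenyl)-6-prenylchromone | COc1cc2occ(-c3ccc(OCOC)c(CC=C(C)C)c3)c(=O)c2c(OC)c1CC=C(C)C | intermediate
19 | lupalbigenin (achiral) | CC(C)=CCc1cc(-c2coc3cc(O)c(CC=C(C)C)c(O)c3c2=O)ccc1O | target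

## Totals
- Total steps: 14.
- Longest linear sequence: 9 (Steps 1–7, 13, 14).

## Three steps most likely to fail
1. **Steps 2–3 (prenylation, then Ir borylation with the prenyl alkene present).** Prenylation can give SN2′ (reverse-prenyl) by-product, and the alkene may be hydroborated during borylation.
   Fallback: change the order. Borylate and oxidise 1,3-dimethoxybenzene first, methylate the resulting phenol to 1,3,5-trimethoxybenzene, then do DoM prenylation, DoM acetylation, and BCl3 mono-demethylation to reach **7**.
2. **Step 5 (BF3/AcOH acylation).** The acid-sensitive prenyl alkene may oligomerise or protonate.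
   Fallback: use Lewis-acid-free ortho-formylation (MgCl2, Et3N, paraformaldehyde) of **6**, then MeMgBr addition and MnO2 oxidation to give **7**.
3. **Step 14 (BBr3 global demethylation).** HBr/BBr3 may cyclise the prenyl phenols to chromans, or the 7-OMe cleavage may be incomplete.
   Fallback: rebuild ring A with MOM ethers in place of methyl ethers (tris-OMOM arene, DoM prenylation and acylation, then selective ring-oxygen unmasking), so the last step is a mild HCl/MeOH hydrolysis.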